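The vessel is closed, stirred and isothermal, and the solid reagent starts undissolved. The charges, readings and questions are these:

common to all: starting material 28 mM; solid reagent 16.8 mM; added ligand 0.21 mM
- west: second substrate 56 mM; free catalyst 0.14 mM; run made earlier
- south-west: second substrate 56 mM; free catalyst 0.21 mM; run made earlier
- amber: second substrate 56.0 mM; free catalyst 0.28 mM; time 12 d
- red: second substrate 56.0 mM; free catalyst 0.28 mM; time 25 d

| run | time / d | target / % | starting material / % |
|---|---|---|---|
| west | 0.625 | 2.7 | 97.0 |
| west | 1.04 | 5.9 | 93.6 |
| west | 2.08 | 17.3 | 81.0 |
| west | 4.00 | 42.2 | 57.0 |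
| west | 8.00 | 52.9 | 40.8 |
| south-west | 0.625 | 2.9 | 95.8 |
| south-west | 1.04 | 7.9 | 91.4 |
| south-west | 2.08 | 22.5 | 77.9 |
| south-west | 4.00 | 48.3 | 49.0 |
| south-west | 8.00 | 51.2 | 40.4 |

(readings scatter by 0.5 percentage points)

- as a solid, counted per litre of solution: solid reagent
- the earlier runs were read with a standard deviation of 0.5 percentage points
- at the start none of the solid reagent is in solution

- which of the two there is more of at the end, amber (target / isomer of the product)
- which of the two there is more of at the end, red (target / isomer of the product)
- amount of target at the end, in percent of the starting material charged, amber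
- amount of target at the end, in percent of the starting material charged, red

By hand I start with the pool. If the solid reagent is the limiting reagent, conversion stops at c(solid reagent)/c(starting material) = 60.0%, and at 8.00 d the west run has converted 59.2% and the south-west run 59.6%. Target then stands below that pool, and I read the shortfall as isomer of the product. I measure it as x = ln(pool/target), which is 0.126 in the west run and 0.159 in the south-west run.

Dividing x by the time gives a pseudo-first-order leak. Timed from zero and scaled to 0.28 mM of catalyst, the pooled leak is 0.0285 d⁻¹. On that leak I reckon 42.6% of target for amber and 29.5% for red.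

The weak link is the clock: the west run reads 17.3% of target at 2.08 d, so target is not there from zero. Interpolating, half the pool is made at 2.96 d in the west run and 2.60 d in the south-west run. Timing each run from there, I define the leak coefficient, the leak per unit time per unit of catalyst charged, as 6.47 M⁻¹ h⁻¹.

The catalyst charges rise in equal steps, so I carry the fall in that time one step further, to 2.25 d. By my reckoning that makes amber's leak 0.0435 d⁻¹. I commit to 39.3% of target in amber, more than the 20.7% of isomer, and to 22.3% in red, less than the 37.7% of isomer.

The forecast gives 40% of target for amber and 23% for red, with target ahead in amber and isomer of the product ahead in red: “Target therefore still leads” at 12 d.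

Amber gives 40.0% of target against 19.6% of isomer, and red gives 25.8% against 33.8%.

    starting material + free catalyst ⇌ catalyst intermediate A (K = 1000 M⁻¹, k = 7400 M⁻¹ h⁻¹)
    partner + catalyst intermediate A → free catalyst + target (k = 240 M⁻¹ h⁻¹)
    second substrate + free catalyst ⇌ catalyst intermediate B (K = 8.90 M⁻¹, k = 210 M⁻¹ h⁻¹)
    partner + catalyst intermediate B → free catalyst + second product (k = 55.0 M⁻¹ h⁻¹)
    solid reagent ⇌ partner, rate k5*(cs5 - [partner]) while solid is left; crystals form when [partner] > cs5 (solubility = 16.0 mM, k = 0.0150 h⁻¹)
    free catalyst + added ligand ⇌ idle complex (K = 1700 M⁻¹, k = 190 M⁻¹ h⁻¹)
    target + free catalyst ⇌ isomer of the product + free catalyst, rate k7*[free catalyst]*[target] forward; the back reaction follows from the equilibrium constant (K = 3.10, k = 91.0 M⁻¹ h⁻¹)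

My reckoning parts from the flask in red, which lies 3.5 percentage points above my figure, while amber lies 0.70 points above. In amber, half the turnover of the step from starting material and free catalyst to catalyst intermediate A up to 12 d is done by 2.31 d, beside my clock start of 2.25 d. A neighbour flask is amber with 0.17 mM of catalyst. The leak coefficient gives it 0.0264 d⁻¹, and timed from 2.60 d that leaves 46.8% of target; the flask holds 47.2%.

Readings and results stem from a simulated flask on assumed constants; the scatter is artificial.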